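**Strategy**

- Ring A is numbered C1 (OH), C3 (diaryl ether oxygen) and C5 (C14 chain). These three groups are mutually meta, which is the pattern a 3-alkylcyclobutenone (supplying C1, C4, C5, C6 and the hydroxyl) and an oxygen-substituted alkyne (supplying C2, C3) give on benzannulation. Ring A is therefore cut at C1–C2, C3–C4 and C1–C6, and the hindered ring B–O–ring A bond is carried in as an aryl alkynyl ether.
- Further cuts: chain terminus to cyclobutenone C3 (alkyllithium addition to 3-ethoxycyclobutenone), alkyne carbon to ring B oxygen (phenol plus trichloroethylene), the C–O bond of the ring B phenol (bromination, borylation, oxidation) and ring B to chain (copper-catalysed Grignard coupling).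
- Forward: ring B is bought, the C14 chain is attached, the phenol is installed and converted into a silyl-capped ynol ether, and the cyclobutenone is added to the far end of the chain. One thermal benzannulation then builds ring A and closes the 20-membered ring together; protodesilylation and demethylation finish.
- Stereochemistry: the target has no stereocentre and no stereogenic double bond, so nothing has to be set.

Key step: step 11

Assumption: ketene is not sold and is taken from a laboratory ketene generator (pyrolysis of acetone).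

**Route**

Step 1
Reactants: 1 tetradecane-1,14-diol
Product: 2 14-bromotetradecan-1-ol
Conditions: 48% aq HBr (1.2 equiv), toluene, reflux
Reagents that add atoms: hydrogen bromide (Br)
Why: Two-phase monobromination of an α,ω-diol (substitution of the protonated alcohol by bromide) should stop at the bromo alcohol, which moves into the toluene layer away from the acid.

Step 2
Reactants: 2 14-bromotetradecan-1-ol
Product: 3 1-bromo-14-chlorotetradecane
Conditions: PPh3, NCS, CH2Cl2, 0 °C → rt
Reagents that add atoms: N-chlorosuccinimide (O=C1CCC(=O)N1Cl)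
Why: Appel-type chlorination through the alkoxyphosphonium salt replaces OH by Cl at room temperature, where chloride should not exchange with the primary bromide.

Step 3
Reactants: 4 1-bromo-3,5-dimethoxybenzene; 3 1-bromo-14-chlorotetradecane
Product: 6 1-(14-chlorotetradecyl)-3,5-dimethoxybenzene, via (3,5-dimethoxyphenyl)magnesium bromide 5 (not isolated)
Conditions: 4, Mg, THF, 50 °C; then 3, Li2CuCl4 (3 mol %), THF, −10 °C → rt
Reagents that add atoms: none
Why: Copper-catalysed cross-coupling of an aryl Grignard reagent with a primary alkyl halide takes place at the C–Br end, the C–Cl end being much less reactive toward the organocopper intermediate.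

Step 4
Reactants: 6 1-(14-chlorotetradecyl)-3,5-dimethoxybenzene
Product: 7 2-bromo-1-(14-chlorotetradecyl)-3,5-dimethoxybenzene
Conditions: NBS (1.0 equiv), MeCN, 0 °C
Reagents that add atoms: N-bromosuccinimide (O=C1CCC(=O)N1Br)
Why: Electrophilic aromatic bromination of 5-alkylresorcinol dimethyl ethers goes para to one methoxy group and ortho to the chain in preference to the more crowded position between the two methoxy groups.

Step 5
Reactants: 7 2-bromo-1-(14-chlorotetradecyl)-3,5-dimethoxybenzene
Product: 10 2-(14-chlorotetradecyl)-4,6-dimethoxyphenol, via aryllithium 8 (not isolated), via lithium aryltrimethoxyborate 9 (not isolated)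
Conditions: n-BuLi (1.05 equiv), THF, −78 °C; B(OMe)3, −78 °C → rt; then 30% H2O2, 2 M NaOH, 0 °C → rt
Reagents that add atoms: hydrogen peroxide (OO)
Why: Bromine–lithium exchange outruns any reaction of n-BuLi with the primary chloride at −78 °C, and borylation followed by peroxide oxidation (aryl shift from boron to oxygen) turns the C–Br bond into C–OH.

Step 6
Reactants: 10 2-(14-chlorotetradecyl)-4,6-dimethoxyphenol
Product: 11 1-(14-chlorotetradecyl)-2-{[(E)-1,2-dichloroethenyl]oxy}-3,5-dimethoxybenzene
Conditions: KH (1.2 equiv), THF, 0 °C; trichloroethylene (1.5 equiv), 0 °C → rt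
Reagents that add atoms: trichloroethylene (ClC=C(Cl)Cl)
Why: Base converts trichloroethylene into dichloroacetylene, to which the potassium phenoxide adds in anti fashion to give the (E)-1,2-dichlorovinyl ether (the standard first stage of ynol ether synthesis), while the alkyl chloride is inert to the phenoxide in THF at room temperature.

Step 7
Reactants: 11 1-(14-chlorotetradecyl)-2-{[(E)-1,2-dichloroethenyl]oxy}-3,5-dimethoxybenzene
Product: 14 {[2-(14-chlorotetradecyl)-4,6-dimethoxyphenoxy]ethynyl}trimethylsilane, via aryl chloroethynyl ether 12 (not isolated), via lithium aryloxyacetylide 13 (not isolated)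
Conditions: n-BuLi (2.3 equiv), THF, −78 → −40 °C; TMSCl, −78 → 0 °C
Reagents that add atoms: chlorotrimethylsilane (C[Si](C)(C)Cl)
Why: Dehydrochlorination to the chloroalkyne and chlorine–lithium exchange give the lithium aryloxyacetylide, whose C-silylation caps the alkyne so that it has no acidic hydrogen and does not polymerise in the later organolithium step.

Step 8
Reactants: 14 {[2-(14-chlorotetradecyl)-4,6-dimethoxyphenoxy]ethynyl}trimethylsilane
Product: 15 {[2-(14-iodotetradecyl)-4,6-dimethoxyphenoxy]ethynyl}trimethylsilane
Conditions: NaI (5 equiv), NaHCO3, 2-butanone, 80 °C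
Reagents that add atoms: sodium iodide ([Na+].[I-])
Why: Finkelstein halide exchange (SN2, driven by precipitation of NaCl) is neutral and should leave the silyl-capped aryl ynol ether untouched.

Step 9
Reactants: 16 ethoxyacetylene
Product: 17 3-ethoxycyclobut-2-en-1-one
Conditions: ketene gas (from pyrolysis of acetone in a ketene lamp), CH2Cl2, 0 °C → rt
Reagents that add atoms: ketene (C=C=O)
Why: Thermal [2+2] cycloaddition of ketene with the electron-rich alkyne gives the cyclobutenone, the nucleophilic terminal alkyne carbon bonding to the ketene carbonyl carbon so that the ethoxy group ends up at C3.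

Step 10
Reactants: 15 {[2-(14-iodotetradecyl)-4,6-dimethoxyphenoxy]ethynyl}trimethylsilane; 17 3-ethoxycyclobut-2-en-1-one
Product: 21 3-(14-{3,5-dimethoxy-2-[(trimethylsilyl)ethynyloxy]phenyl}tetradecyl)cyclobut-2-en-1-one, via alkyllithium 18 (not isolated), via lithium alkoxide adduct 19 (not isolated), via tertiary trifluoroacetate 20 (not isolated)
Conditions: 15, t-BuLi (2.1 equiv), Et2O–pentane, −78 °C; 17, −78 °C; TFAA (1.1 equiv), −78 °C; then sat. aq NaHCO3, −78 °C → rt
Reagents that add atoms: water (O)
Why: Iodine–lithium exchange is complete within minutes at −78 °C, and 1,2-addition to the vinylogous ester followed by acylation-triggered ionisation of the tertiary alkoxide and hydrolysis of the ethoxy-stabilised cation (Stork–Danheiser-type transposition, the standard route to 3-alkylcyclobutenones) gives the enone without exposing the ynol ether to aqueous acid; the carbinol centre of 19 is racemic and transient.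

Step 11
Reactants: 21 3-(14-{3,5-dimethoxy-2-[(trimethylsilyl)ethynyloxy]phenyl}tetradecyl)cyclobut-2-en-1-one
Product: 26 silylated macrocyclic phenol (ring A with OH at C1 and SiMe3 at C2; ring B as dimethyl ether), via vinylketene 22 (not isolated), via macrocyclic alkenylcyclobutenone 23 (not isolated), via dienylketene 24 (not isolated), via cyclohexadienone 25 (not isolated)
Conditions: syringe-pump addition (12 h) of 21 to toluene at 110 °C (final 1 mM); then 110 °C, 6 h
Reagents that add atoms: none
Why: Proposed new method: heating opens the cyclobutenone by reversible four-electron electrocyclic cleavage to vinylketene 22, and the tethered ynol ether adds to the ketene in a [2+2] cycloaddition (silyl-bearing alkyne carbon to the ketene carbonyl carbon, oxygen-bearing alkyne carbon to the ketene α-carbon), which closes the 20-membered ring end-to-end as alkenylcyclobutenone 23. A second four-electron ring opening gives dienylketene 24, six-electron electrocyclisation between the ketene carbon and the terminal methylene forms the six-membered carbocycle 25, and tautomerisation aromatises it to the phenol, so that the ring A bonds C1–C2, C3–C4 and C1–C6 arise in one operation. The closest known reaction is the intermolecular Danheiser benzannulation of 3-alkylcyclobutenones with alkoxy- and siloxyalkynes, which gives 5-alkylresorcinol monoethers; neither a macrocyclising version nor an aryl silylalkynyl ether as ketenophile has been described. No stereocentre remains in the product, since the sp3 carbon of 23 and the alkene geometry of 24 are lost on aromatisation. The required regioselectivity rests on the polarisation of the ynol ether, which places the aryloxy group meta to the new hydroxyl and the silyl group between them. Ring closure over oligomerisation is favoured by slow addition at high dilution, because unreacted vinylketene reverts to the cyclobutenone, the aryl alkynyl ether has no β-hydrogen for retro-ene loss of ketene, and the 14-methylene tether adds no strain to the macrocyclic transition state.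

Step 12
Reactants: 26 silylated macrocyclic phenol
Product: 27 macrocyclic phenol with ring B as dimethyl ether
Conditions: TFA, CH2Cl2, 0 °C → rt
Reagents that add atoms: none
Why: Protodesilylation by ipso protonation should be fast at an arylsilane carbon that is ortho to a hydroxyl and an aryloxy group and para to the alkyl chain, while the diaryl ether and the methyl ethers are inert to TFA.

Step 13
Reactants: 27 macrocyclic phenol with ring B as dimethyl ether
Product: 28 CNP0173380.0
Conditions: BBr3 (6 equiv), CH2Cl2, −78 °C → rt; then H2O, 0 °C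
Reagents that add atoms: none
Why: BBr3 cleaves aryl methyl ethers through the O–B adduct and bromide attack at methyl (Lewis acid demethylation), whereas the diaryl ether offers no alkyl carbon for attack and should survive.

**Compound list**

1 | tetradecane-1,14-diol | OCCCCCCCCCCCCCCO | starting material
2 | 14-bromotetradecan-1-ol | OCCCCCCCCCCCCCCBr | intermediate
3 | 1-bromo-14-chlorotetradecane | ClCCCCCCCCCCCCCCBr | intermediate
4 | 1-bromo-3,5-dimethoxybenzene | COc1cc(Br)cc(OC)c1 | starting material
5 | (3,5-dimethoxyphenyl)magnesium bromide | COc1cc([Mg]Br)cc(OC)c1 | intermediate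
6 | 1-(14-chlorotetradecyl)-3,5-dimethoxybenzene | ClCCCCCCCCCCCCCCc1cc(OC)cc(OC)c1 | intermediate
7 | 2-bromo-1-(14-chlorotetradecyl)-3,5-dimethoxybenzene | ClCCCCCCCCCCCCCCc1cc(OC)cc(OC)c1Br | intermediate
8 | [2-(14-chlorotetradecyl)-4,6-dimethoxyphenyl]lithium | ClCCCCCCCCCCCCCCc1cc(OC)cc(OC)c1[Li] | intermediate
9 | lithium [2-(14-chlorotetradecyl)-4,6-dimethoxyphenyl]trimethoxyborate | ClCCCCCCCCCCCCCCc1cc(OC)cc(OC)c1[B-](OC)(OC)OC.[Li+] | intermediate
10 | 2-(14-chlorotetradecyl)-4,6-dimethoxyphenol | ClCCCCCCCCCCCCCCc1cc(OC)cc(OC)c1O | intermediate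
11 | 1-(14-chlorotetradecyl)-2-{[(E)-1,2-dichloroethenyl]oxy}-3,5-dimethoxybenzene | ClCCCCCCCCCCCCCCc1cc(OC)cc(OC)c1O/C(Cl)=C\Cl | intermediate
12 | 1-(14-chlorotetradecyl)-2-(chloroethynyloxy)-3,5-dimethoxybenzene | ClCCCCCCCCCCCCCCc1cc(OC)cc(OC)c1OC#CCl | intermediate
13 | lithium [2-(14-chlorotetradecyl)-4,6-dimethoxyphenoxy]acetylide | ClCCCCCCCCCCCCCCc1cc(OC)cc(OC)c1OC#C[Li] | intermediate
14 | {[2-(14-chlorotetradecyl)-4,6-dimethoxyphenoxy]ethynyl}trimethylsilane | ClCCCCCCCCCCCCCCc1cc(OC)cc(OC)c1OC#C[Si](C)(C)C | intermediate
15 | {[2-(14-iodotetradecyl)-4,6-dimethoxyphenoxy]ethynyl}trimethylsilane | ICCCCCCCCCCCCCCc1cc(OC)cc(OC)c1OC#C[Si](C)(C)C | intermediate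
16 | ethoxyacetylene | CCOC#C | starting material
17 | 3-ethoxycyclobut-2-en-1-one | CCOC1=CC(=O)C1 | intermediate
18 | (14-{3,5-dimethoxy-2-[(trimethylsilyl)ethynyloxy]phenyl}tetradecyl)lithium | [Li]CCCCCCCCCCCCCCc1cc(OC)cc(OC)c1OC#C[Si](C)(C)C | intermediate
19 | lithium 1-(14-{3,5-dimethoxy-2-[(trimethylsilyl)ethynyloxy]phenyl}tetradecyl)-3-ethoxycyclobut-2-en-1-olate (racemic) | CCOC1=CC(O[Li])(C1)CCCCCCCCCCCCCCc2cc(OC)cc(OC)c2OC#C[Si](C)(C)C | intermediate
20 | 1-(14-{3,5-dimethoxy-2-[(trimethylsilyl)ethynyloxy]phenyl}tetradecyl)-3-ethoxycyclobut-2-en-1-yl trifluoroacetate (racemic) | CCOC1=CC(OC(=O)C(F)(F)F)(C1)CCCCCCCCCCCCCCc2cc(OC)cc(OC)c2OC#C[Si](C)(C)C | intermediate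
21 | 3-(14-{3,5-dimethoxy-2-[(trimethylsilyl)ethynyloxy]phenyl}tetradecyl)cyclobut-2-en-1-one | O=C1C=C(C1)CCCCCCCCCCCCCCc2cc(OC)cc(OC)c2OC#C[Si](C)(C)C | intermediate
22 | 17-{3,5-dimethoxy-2-[(trimethylsilyl)ethynyloxy]phenyl}-3-methylideneheptadec-1-en-1-one (vinylketene) | O=C=CC(=C)CCCCCCCCCCCCCCc1cc(OC)cc(OC)c1OC#C[Si](C)(C)C | intermediate
23 | macrocyclic cyclobut-2-en-1-one with SiMe3 at C2, the ring B oxygen at C3 and the 1-methylidene end of the chain at C4; 20-membered ring through C3, C4, the alkenyl carbon, fourteen CH2, ring B and oxygen (racemic) | O=C1C([Si](C)(C)C)=C2Oc3c(OC)cc(OC)cc3CCCCCCCCCCCCCCC(=C)C12 | intermediate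
24 | macrocyclic dienylketene: 20-membered ring holding the enol ether C=C and the 1,1-disubstituted alkene carbon, with an exocyclic silylketene on the oxygen-bearing alkene carbon, cis to the methylidene-bearing carbon | O=C=C([Si](C)(C)C)/C1=C\C(=C)CCCCCCCCCCCCCCc2cc(OC)cc(OC)c2O1 | intermediate
25 | macrocyclic cyclohexa-2,4-dien-1-one: SiMe3 at C2, ring B oxygen at C3, chain at C5, CH2 at C6 | O=C1CC2=CC(=C1[Si](C)(C)C)Oc3c(OC)cc(OC)cc3CCCCCCCCCCCCCC2 | intermediate
26 | silylated macrocyclic phenol: ring A with OH at C1, SiMe3 at C2, ring B oxygen at C3 and the chain at C5; ring B with OMe ortho and para to the ether oxygen and the chain at the other ortho position; 20-membered ring | Oc1cc2cc(c1[Si](C)(C)C)Oc3c(OC)cc(OC)cc3CCCCCCCCCCCCCC2 | intermediate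
27 | macrocyclic phenol with ring B as dimethyl ether (26 without the silyl group) | Oc1cc2cc(c1)Oc3c(OC)cc(OC)cc3CCCCCCCCCCCCCC2 | intermediate
28 | CNP0173380.0 (ring A 3-aryloxy-5-alkylphenol, ring B 4,6-dihydroxy, 14 CH2 bridge) | Oc1cc2cc(c1)Oc1c(O)cc(O)cc1CCCCCCCCCCCCCC2 | target

**Count and risks**

Total step count: 13. Longest linear sequence: 12 steps (steps 1–8 and 10–13); step 9 is a one-step side branch.

Steps most likely to fail:

1. Step 11 (Proposed new method). Intermolecular ketene–alkyne addition or ketene dimerisation may outrun the macrocyclic [2+2] event, the silyl group may slow the cycloaddition, and ketene intermediates may acylate the product phenol. The fallback uses known chemistry, sets out from 10 and rejoins the route at 28. Phenol 10 is converted with NaI in 2-butanone into 2-(14-iodotetradecyl)-4,6-dimethoxyphenol F1. 1,3-Dibromo-5-methoxybenzene is mono-metallated with i-PrMgCl·LiCl (THF, −15 °C) to (3-bromo-5-methoxyphenyl)magnesium chloride F2. An excess of F2 (the first equivalent deprotonates the phenol) is coupled with F1 under Li2CuCl4 catalysis to give 2-[14-(3-bromo-5-methoxyphenyl)tetradecyl]-4,6-dimethoxyphenol F3. Intramolecular Ullmann etherification (CuI, N,N-dimethylglycine, Cs2CO3, dioxane, 100 °C, slow addition) closes the 20-membered ring at the diaryl ether bond and gives the macrocyclic trimethyl ether F4. BBr3 then cleaves the three methyl ethers to 28.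

2. Step 10. The alkyllithium may attack the ynol ether (at the oxygen-bearing carbon with loss of aryloxide, or at silicon), it may enolise 17 instead of adding, or the ynol ether may be acylated or hydrated during the transposition. The fallback sets out from 15 and rejoins the route at 26; it uses no organolithium and no acid. Iodide 15 alkylates the sodium salt of diethyl (2-oxopropyl)phosphonate (NaH, THF–DMF) to give diethyl (17-{3,5-dimethoxy-2-[(trimethylsilyl)ethynyloxy]phenyl}-2-oxoheptadecan-3-yl)phosphonate F5. Horner–Wadsworth–Emmons reaction with paraformaldehyde (K2CO3, THF) gives 17-{3,5-dimethoxy-2-[(trimethylsilyl)ethynyloxy]phenyl}-3-methylideneheptadecan-2-one F6. Enolisation at the methyl group with LiN(SiMe3)2 and acylation with CF3CO2CH2CF3 (−78 °C) gives 19-{3,5-dimethoxy-2-[(trimethylsilyl)ethynyloxy]phenyl}-1,1,1-trifluoro-5-methylidenenonadecane-2,4-dione F7, which is not isolated. Diazo transfer from MsN3 (Et3N, H2O, MeCN) with loss of the trifluoroacetyl group gives 1-diazo-17-{3,5-dimethoxy-2-[(trimethylsilyl)ethynyloxy]phenyl}-3-methylideneheptadecan-2-one F8. Irradiation of F8 (300 nm, CH2Cl2, high dilution) should bring about a photochemical Wolff rearrangement to the same vinylketene 22, and warming completes the cascade through 23–25 to 26.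

3. Step 6. The doubly ortho-substituted phenoxide may add sluggishly to dichloroacetylene, and under the more forcing carbonate/DMF conditions it would be O-alkylated by the chloroalkyl chain of a second molecule. The fallback sets out from 10 and rejoins the route at 11; the electrophilic chain end is masked while the phenoxide chemistry is done. KOAc with catalytic NaI in DMF (80 °C, the phenol stays protonated) exchanges the chloride for acetate and gives 14-(2-hydroxy-3,5-dimethoxyphenyl)tetradecyl acetate F9. Dichlorovinylation can then be forced (K2CO3, trichloroethylene, DMF, 70 °C) to 14-(2-{[(E)-1,2-dichloroethenyl]oxy}-3,5-dimethoxyphenyl)tetradecyl acetate F10. Methanolysis (K2CO3, MeOH, rt) gives 14-(2-{[(E)-1,2-dichloroethenyl]oxy}-3,5-dimethoxyphenyl)tetradecan-1-ol F11, and PPh3/NCS (CH2Cl2, 0 °C → rt) restores the chloride to give 11.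

**Further compounds**

F1 | step 11 | 2-(14-iodotetradecyl)-4,6-dimethoxyphenol | ICCCCCCCCCCCCCCc1cc(OC)cc(OC)c1O
F2 | step 11 | (3-bromo-5-methoxyphenyl)magnesium chloride | COc1cc(Br)cc([Mg]Cl)c1
F3 | step 11 | 2-[14-(3-bromo-5-methoxyphenyl)tetradecyl]-4,6-dimethoxyphenol | COc1cc(Br)cc(c1)CCCCCCCCCCCCCCc2cc(OC)cc(OC)c2O
F4 | step 11 | macrocyclic trimethyl ether (28 with all three hydroxyl groups as methyl ethers) | COc1cc2cc(c1)Oc3c(OC)cc(OC)cc3CCCCCCCCCCCCCC2
F5 | step 10 | diethyl (17-{3,5-dimethoxy-2-[(trimethylsilyl)ethynyloxy]phenyl}-2-oxoheptadecan-3-yl)phosphonate | CCOP(=O)(OCC)C(C(C)=O)CCCCCCCCCCCCCCc1cc(OC)cc(OC)c1OC#C[Si](C)(C)C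
F6 | step 10 | 17-{3,5-dimethoxy-2-[(trimethylsilyl)ethynyloxy]phenyl}-3-methylideneheptadecan-2-one | CC(=O)C(=C)CCCCCCCCCCCCCCc1cc(OC)cc(OC)c1OC#C[Si](C)(C)C
F7 | step 10 | 19-{3,5-dimethoxy-2-[(trimethylsilyl)ethynyloxy]phenyl}-1,1,1-trifluoro-5-methylidenenonadecane-2,4-dione | FC(F)(F)C(=O)CC(=O)C(=C)CCCCCCCCCCCCCCc1cc(OC)cc(OC)c1OC#C[Si](C)(C)C
F8 | step 10 | 1-diazo-17-{3,5-dimethoxy-2-[(trimethylsilyl)ethynyloxy]phenyl}-3-methylideneheptadecan-2-one | [N-]=[N+]=CC(=O)C(=C)CCCCCCCCCCCCCCc1cc(OC)cc(OC)c1OC#C[Si](C)(C)C
F9 | step 6 | 14-(2-hydroxy-3,5-dimethoxyphenyl)tetradecyl acetate | CC(=O)OCCCCCCCCCCCCCCc1cc(OC)cc(OC)c1O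
F10 | step 6 | 14-(2-{[(E)-1,2-dichloroethenyl]oxy}-3,5-dimethoxyphenyl)tetradecyl acetate | CC(=O)OCCCCCCCCCCCCCCc1cc(OC)cc(OC)c1O/C(Cl)=C\Cl
F11 | step 6 | 14-(2-{[(E)-1,2-dichloroethenyl]oxy}-3,5-dimethoxyphenyl)tetradecan-1-ol | OCCCCCCCCCCCCCCc1cc(OC)cc(OC)c1O/C(Cl)=C\Cl
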